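**Plan**
- Retrosynthesis: the two CO2H groups are traced back to CH2OH arms tied as an acetonide. Both C3–C6′ and C4–C6′ bonds are then cut in one operation, giving a cyclobutane-1,2-dicarboxylic acid and two molecules of a 6-sulfonylpyranone. The cyclobutane is finally cut across C1–C4 and C2–C3 into dimethylmaleic anhydride and a cyclic Z-alkene.
- Enabling feature: with the cyclobutane numbered C1, C2 (CH–CO2H) and C3, C4 (C(CH3)–pyranonyl), C3 and C4 each sit on C6′ of a 2-pyranone. C6′ is the δ-terminus of the C2′(=O)–C3′=C4′–C5′=C6′ dienoate next to the ring oxygen. With a sulfonyl group there, C6′ can accept a tertiary cyclobutyl radical and regain the pyranone by loss of sulfinate.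
- Forward order: the pyranone ring is closed by lactonisation and functionalised at C6′; the cyclobutane ring arises by sensitised [2+2]; the two pyranones are then joined to C3 and C4; the diol is finally oxidised to the diacid.
- Stereochemistry: the target is meso. C1/C2 become cis because the alkene is cyclic. C3/C4 are set in the key step by attack on the face opposite the ring-fused CH2O arms.

Key step: step 8

Remark: compounds 12, 13 and 15–18 are meso; 14 is racemic and its SMILES shows one enantiomer. The cyclobutane numbering C1–C4 of the target is used for all cyclobutanes.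

**Route**

Step 1
Reactants: 1 ethyl 2-methylacetoacetate; 2 ethyl formate
Product: 4 ethyl 2-methyl-3,5-dioxopentanoate (mainly as its 5-hydroxy-4-enone enol), via keto ester dianion 3 (not isolated)
Conditions: 1 (2 equiv), NaH then n-BuLi, THF, 0 °C; 2, −78 → 0 °C; 1 M HCl
Reagents that add atoms: none
Why: Claisen-type C-formylation of a β-keto ester dianion, in which the terminal (γ) carbanion is the more reactive site and attacks the formate while the second equivalent of dianion takes up the proton of the more acidic product; the C2 stereocentre is labile and disappears in step 2.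

Step 2
Reactants: 4 ethyl 2-methyl-3,5-dioxopentanoate
Product: 5 4-hydroxy-3-methyl-2H-pyran-2-one
Conditions: DBU, PhMe, 80 °C; 1 M HCl work-up
Reagents that add atoms: none
Why: Base-mediated enol lactonisation of a 3,5-dicarbonyl ester, the standard entry to 4-hydroxy-2-pyranones: the C5 enolate oxygen attacks the ester carbonyl in a 6-exo-trig acyl substitution and loss of ethanol gives the conjugated ring.

Step 3
Reactants: 5 4-hydroxy-3-methyl-2H-pyran-2-one
Product: 6 4-methoxy-3-methyl-2H-pyran-2-one
Conditions: Me2SO4, K2CO3, acetone, reflux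
Reagents that add atoms: dimethyl sulfate, COS(=O)(=O)OC
Why: O-Alkylation of the ambident hydroxypyranone anion under these conditions is expected to favour the 4-methoxy-2-pyranone over the isomeric 2-methoxy-4-pyranone, which chromatography would remove.

Step 4
Reactants: 6 4-methoxy-3-methyl-2H-pyran-2-one
Product: 8 4-methoxy-3-methyl-6-(phenylsulfanyl)-2H-pyran-2-one, via 6-magnesiated pyranone 7 (not isolated)
Conditions: TMPMgCl·LiCl, THF, −40 °C; PhSSPh, −40 → 0 °C; sat. aq. NH4Cl
Reagents that add atoms: diphenyl disulfide, c1ccc(SSc2ccccc2)cc1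
Why: Deprotonative metalation with a hindered TMP–magnesium amide at C6′–H, the most acidic ring C–H (α to the ring oxygen, the type of metalation known for C2 of chromones and 4-pyranones and C6 of 2-pyridones), followed by sulfenylation of the heteroarylmagnesium; C3′ is blocked by methyl and the lactone tolerates the non-nucleophilic base at low temperature.

Step 5
Reactants: 8 4-methoxy-3-methyl-6-(phenylsulfanyl)-2H-pyran-2-one
Product: 9 4-methoxy-3-methyl-6-(phenylsulfonyl)-2H-pyran-2-one
Conditions: mCPBA (2.2 equiv), CH2Cl2, 0 °C → rt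
Reagents that add atoms: mCPBA, O=C(OO)c1cccc(Cl)c1
Why: Peracid oxidation of the sulfide through the sulfoxide to the sulfone; the pyranone double bonds are electron-poor (vinylogous carbonate type) and should not be epoxidised.

Step 6
Reactants: 10 dimethylmaleic anhydride; 11 4,7-dihydro-2,2-dimethyl-1,3-dioxepine
Product: 12 cis-anti-cis photoadduct, 4,4,8,9-tetramethyl-3,5-dioxabicyclo[5.2.0]nonane-8,9-dicarboxylic anhydride (anhydride ring trans to the dioxepane, methyls cis to the CH2O arms)
Conditions: hν (350 nm, Pyrex), benzophenone (cat.), MeCN, 20 °C, excess 11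
Reagents that add atoms: none
Why: Triplet-sensitised [2+2] photocycloaddition in which benzophenone transfers triplet energy to the anhydride, which adds to the alkene through a 1,4-biradical; the cyclic Z-alkene cannot lose its geometry, so C1 and C2 become cis, both ring fusions are cis, and the anhydride is expected anti to the dioxepane, a relationship at C3/C4 that is in any case erased in step 8.

Step 7
Reactants: 12 cis-anti-cis anhydride
Product: 13 4,4,8,9-tetramethyl-3,5-dioxabicyclo[5.2.0]nonane-8,9-dicarboxylic acid (meso; the two CO2H cis to each other and trans to the CH2O arms)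
Conditions: NaOH (2.2 equiv), THF/H2O, 0 °C → rt; cold 1 M HCl to pH 3–4 under EtOAc, immediate extraction
Reagents that add atoms: sodium hydroxide (NaOH), [Na+].[OH-]
Why: Saponification of the strained cyclic anhydride under basic conditions that leave the acetonide untouched, followed by brief cold acidification so that the seven-membered acetal survives; the diacid is used at once.

Step 8
Reactants: 13 acetonide diacid; 9 4-methoxy-3-methyl-6-(phenylsulfonyl)-2H-pyran-2-one (two molecules react)
Product: 15 8,9-bis(4-methoxy-3-methyl-2-oxo-2H-pyran-6-yl)-4,4,8,9-tetramethyl-3,5-dioxabicyclo[5.2.0]nonane (meso; pyranones cis to each other and trans to the CH2O arms), via mono-pyranonyl acid 14 (not isolated)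
Conditions: [Ir(dF(CF3)ppy)2(dtbbpy)]PF6 (2 mol %), K2HPO4 (2.5 equiv), 9 (3 equiv), degassed DMF, 450 nm LEDs, 25 °C
Reagents that add atoms: none
Why: Proposed new method: the photoexcited trivalent iridium complex oxidises a tertiary carboxylate of 13, loss of CO2 gives a tertiary cyclobutyl radical that adds ipso at C6′ of 9, and the adduct radical delocalised over C5′/C3′ expels PhSO2•, which divalent iridium reduces to sulfinate to close the cycle; the remaining carboxylate of 14 then reacts in the same way. The closest known reaction types are the photoredox decarboxylative alkenylation of carboxylic acids with vinyl sulfones and the radical ipso-substitution of heteroaryl sulfones (radical addition, then sulfonyl loss). No ring is closed. Both new quaternary stereocentres, C3 and C4, are set by substrate control: the near-planar radical should be attacked on the convex face of the bicyclo[5.2.0] skeleton, away from the adjacent and the cross-ring CH2O arm and from the methyl on the neighbouring carbon, so each pyranone ends trans to the dioxepane and cis to the other pyranone, and because the radical is planar the original configuration of the carboxyl-bearing carbons does not matter. The step needs ipso regioselectivity, which the sulfonyl group secures because only addition at C6′ gives a radical conjugated with the lactone carbonyl and a β-sulfonyl bond that can fragment. It also needs radical rather than ionic substitution at C6′, which the low nucleophilicity of the hindered tertiary carboxylate and the mild, sparingly soluble base should secure.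

Step 9
Reactants: 15 bis(pyranonyl) acetonide
Product: 16 meso-[3,4-dimethyl-3,4-bis(4-methoxy-3-methyl-2-oxo-2H-pyran-6-yl)cyclobutane-1,2-diyl]dimethanol (both CH2OH and both CH3 on one face, both pyranones on the other)
Conditions: AcOH/H2O (4:1), 40 °C
Reagents that add atoms: none
Why: Acid-catalysed hydrolysis of the seven-membered acetonide, which is far more labile than the pyranone methyl enol ether (a vinylogous ester) in dilute acetic acid.

Step 10
Reactants: 16 diol
Product: 17 meso-3,4-dimethyl-3,4-bis(4-methoxy-3-methyl-2-oxo-2H-pyran-6-yl)cyclobutane-1,2-dicarbaldehyde (CHO groups cis to each other and to the methyls)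
Conditions: (COCl)2, DMSO, CH2Cl2, −78 °C; iPr2NEt, −78 → −20 °C; pH 7 buffer; crude used at once
Reagents that add atoms: none
Why: Swern oxidation, in which both hydroxyls are converted into alkoxysulfonium ions before the base is added so that no hydroxy aldehyde can close to a lactol, while the hindered base and low temperature are chosen to avoid epimerisation of the crowded all-cis dialdehyde at C1/C2.

Step 11
Reactants: 17 dialdehyde
Product: 18 CNP0574758.1, meso-3,4-dimethyl-3,4-bis(4-methoxy-3-methyl-2-oxo-2H-pyran-6-yl)cyclobutane-1,2-dicarboxylic acid (CO2H groups cis to each other and to both methyls, trans to both pyranones)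
Conditions: NaClO2, NaH2PO4, 2-methyl-2-butene, t-BuOH/H2O, 0 °C → rt
Reagents that add atoms: sodium chlorite (NaClO2), [Na+].[O-]Cl=O
Why: Pinnick oxidation in a weakly acidic buffer converts both aldehydes into acids without enolisation at C1/C2, and 2-methyl-2-butene removes HOCl before it can chlorinate C5′ of the pyranones.

**Compound list**

1 | ethyl 2-methylacetoacetate | CCOC(=O)C(C)C(C)=O | starting material
2 | ethyl formate | CCOC=O | starting material
3 | sodium lithium dianion of ethyl 2-methylacetoacetate (not isolated) | [Na+].[Li+].CCOC([O-])=C(C)C(=C)[O-] | intermediate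
4 | ethyl 2-methyl-3,5-dioxopentanoate (racemic, mainly enol) | CCOC(=O)C(C)C(=O)CC=O | intermediate
5 | 4-hydroxy-3-methyl-2H-pyran-2-one | Cc1c(O)ccoc1=O | intermediate
6 | 4-methoxy-3-methyl-2H-pyran-2-one | COc1ccoc(=O)c1C | intermediate
7 | 6-(chloromagnesio)-4-methoxy-3-methyl-2H-pyran-2-one, LiCl complex (not isolated) | COc1cc([Mg]Cl)oc(=O)c1C.[Li+].[Cl-] | intermediate
8 | 4-methoxy-3-methyl-6-(phenylsulfanyl)-2H-pyran-2-one | COc1cc(Sc2ccccc2)oc(=O)c1C | intermediate
9 | 4-methoxy-3-methyl-6-(phenylsulfonyl)-2H-pyran-2-one | COc1cc(S(=O)(=O)c2ccccc2)oc(=O)c1C | intermediate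
10 | dimethylmaleic anhydride | CC1=C(C)C(=O)OC1=O | starting material
11 | 4,7-dihydro-2,2-dimethyl-1,3-dioxepine | CC1(C)OCC=CCO1 | starting material
12 | cis-anti-cis 4,4,8,9-tetramethyl-3,5-dioxabicyclo[5.2.0]nonane-8,9-dicarboxylic anhydride (meso) | C[C@]1(C(=O)OC2=O)[C@@H]3COC(C)(C)OC[C@@H]3[C@]12C | intermediate
13 | 4,4,8,9-tetramethyl-3,5-dioxabicyclo[5.2.0]nonane-8,9-dicarboxylic acid (meso, CO2H trans to the CH2O arms) | C[C@]1(C(=O)O)[C@@H]2COC(C)(C)OC[C@@H]2[C@@]1(C)C(=O)O | intermediate
14 | 9-(4-methoxy-3-methyl-2-oxo-2H-pyran-6-yl)-4,4,8,9-tetramethyl-3,5-dioxabicyclo[5.2.0]nonane-8-carboxylic acid (racemic, pyranone and CO2H trans to the CH2O arms; not isolated) | C[C@]1(c3cc(OC)c(C)c(=O)o3)[C@@H]2COC(C)(C)OC[C@@H]2[C@@]1(C)C(=O)O | intermediate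
15 | 8,9-bis(4-methoxy-3-methyl-2-oxo-2H-pyran-6-yl)-4,4,8,9-tetramethyl-3,5-dioxabicyclo[5.2.0]nonane (meso) | C[C@]1(c3cc(OC)c(C)c(=O)o3)[C@@H]2COC(C)(C)OC[C@@H]2[C@@]1(C)c1cc(OC)c(C)c(=O)o1 | intermediate
16 | meso-[3,4-dimethyl-3,4-bis(4-methoxy-3-methyl-2-oxo-2H-pyran-6-yl)cyclobutane-1,2-diyl]dimethanol | C[C@]1(c2cc(OC)c(C)c(=O)o2)[C@H](CO)[C@H](CO)[C@@]1(C)c1cc(OC)c(C)c(=O)o1 | intermediate
17 | meso-3,4-dimethyl-3,4-bis(4-methoxy-3-methyl-2-oxo-2H-pyran-6-yl)cyclobutane-1,2-dicarbaldehyde | C[C@]1(c2cc(OC)c(C)c(=O)o2)[C@H](C=O)[C@H](C=O)[C@@]1(C)c1cc(OC)c(C)c(=O)o1 | intermediate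
18 | CNP0574758.1, meso-3,4-dimethyl-3,4-bis(4-methoxy-3-methyl-2-oxo-2H-pyran-6-yl)cyclobutane-1,2-dicarboxylic acid | COc1cc([C@@]2(C)[C@H](C(=O)O)[C@H](C(=O)O)[C@@]2(C)c2cc(OC)c(C)c(=O)o2)oc(=O)c1C | target

**Count and risks**

Total steps: 11. Longest linear sequence: 9 steps (steps 1–5, then 8–11).

Steps most likely to fail:

1. Step 8 (proposed new method).
 - Process at risk: addition of the hindered tertiary radical to the fully substituted C6′ may be too slow, above all for the second union next to a freshly made quaternary centre. The radical would then be lost by hydrogen abstraction, or the carboxylate would attack C6′ ionically. The facial selectivity of either addition may also erode.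
 - Fallback (known chemistry, a biomimetic photodimerisation): it sets out from 6 and returns to the route at 18.
 - Compound 6 is magnesiated as in step 4 and quenched with I2 to give 6-iodo-4-methoxy-3-methyl-2H-pyran-2-one F1.
 - Stille coupling with tert-butyl (E)-3-(tributylstannyl)but-2-enoate (Pd(PPh3)4, CuI, DMF) should give, with retention of alkene geometry, tert-butyl (E)-3-(4-methoxy-3-methyl-2-oxo-2H-pyran-6-yl)but-2-enoate F2.
 - TFA in CH2Cl2 should free (E)-3-(4-methoxy-3-methyl-2-oxo-2H-pyran-6-yl)but-2-enoic acid F3.
 - Two molecules of the acid are esterified on naphthalene-1,8-diol (EDC·HCl, DMAP) to the template diester naphthalene-1,8-diyl bis[(E)-3-(4-methoxy-3-methyl-2-oxo-2H-pyran-6-yl)but-2-enoate] F4, which holds the two E-alkenes stacked head to head.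
 - Irradiation at 365 nm should then give, by template-directed [2+2] photodimerisation, the syn head-to-head cyclobutane still bridged by the template, the naphthalene-1,8-diyl cyclobutane-1,2-dicarboxylate F5. The E geometry places each methyl cis to its ester and the two pyranones cis to each other.
 - Mild hydrolysis of the two aryl esters (LiOH, THF/H2O, 0 °C) would release 18.

2. Step 4.
 - Process at risk: deprotonation may compete at C5′–H next to the methoxy group, or the amide base may attack the lactone, so that sulfur is not delivered cleanly to C6′.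
 - Fallback: it sets out from 6 and returns at 9, so step 5 is bypassed.
 - Iridium-catalysed C–H borylation ([Ir(OMe)(cod)]2, dtbpy, B2pin2, THF, 60 °C) should go to C6′–H, the only ring C–H without a substituent on the neighbouring carbon, and give 4-methoxy-3-methyl-6-(4,4,5,5-tetramethyl-1,3,2-dioxaborolan-2-yl)-2H-pyran-2-one F6.
 - Chan–Lam-type coupling of this boronate with PhSO2Na mediated by Cu(OAc)2 in air would give sulfone 9 directly, under neutral conditions without a strong base.

3. Step 10.
 - Process at risk: base-induced epimerisation at C1/C2 of the crowded all-cis dialdehyde, or lactol formation if one hydroxyl is oxidised before the other is activated.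
 - Fallback: it sets out from 16 and returns at 18, replacing steps 10 and 11.
 - Oxidative lactonisation of the cis-1,4-diol with catalytic TEMPO and PhI(OAc)2 in CH2Cl2 should give the cis-fused γ-lactone, 6,7-dimethyl-6,7-bis(4-methoxy-3-methyl-2-oxo-2H-pyran-6-yl)-3-oxabicyclo[3.2.0]heptan-2-one F7. Its ring fusion locks C1/C2 against epimerisation.
 - Opening with one equivalent of LiOH in THF/H2O at 0 °C gives the hydroxy acid, 2-(hydroxymethyl)-3,4-dimethyl-3,4-bis(4-methoxy-3-methyl-2-oxo-2H-pyran-6-yl)cyclobutane-1-carboxylic acid F8, as its lithium salt.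
 - Without acidification, the primary alcohol is oxidised in the same flask with catalytic TEMPO, NaClO2 and catalytic NaOCl in pH 6.7 phosphate buffer/MeCN to give 18.

**Further compounds**

F1 | step 8 | 6-iodo-4-methoxy-3-methyl-2H-pyran-2-one | COc1cc(I)oc(=O)c1C
F2 | step 8 | tert-butyl (E)-3-(4-methoxy-3-methyl-2-oxo-2H-pyran-6-yl)but-2-enoate | COc1cc(/C(C)=C/C(=O)OC(C)(C)C)oc(=O)c1C
F3 | step 8 | (E)-3-(4-methoxy-3-methyl-2-oxo-2H-pyran-6-yl)but-2-enoic acid | COc1cc(/C(C)=C/C(=O)O)oc(=O)c1C
F4 | step 8 | naphthalene-1,8-diyl bis[(E)-3-(4-methoxy-3-methyl-2-oxo-2H-pyran-6-yl)but-2-enoate] | COc1cc(/C(C)=C/C(=O)Oc2cccc3cccc(OC(=O)/C=C(C)/c4cc(OC)c(C)c(=O)o4)c23)oc(=O)c1C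
F5 | step 8 | naphthalene-1,8-diyl meso-3,4-dimethyl-3,4-bis(4-methoxy-3-methyl-2-oxo-2H-pyran-6-yl)cyclobutane-1,2-dicarboxylate (template-bridged) | C[C@]1(c2cc(OC)c(C)c(=O)o2)[C@H](C(=O)Oc2cccc3cccc(OC4=O)c23)[C@H]4[C@@]1(C)c1cc(OC)c(C)c(=O)o1
F6 | step 4 | 4-methoxy-3-methyl-6-(4,4,5,5-tetramethyl-1,3,2-dioxaborolan-2-yl)-2H-pyran-2-one | COc1cc(B2OC(C)(C)C(C)(C)O2)oc(=O)c1C
F7 | step 10 | cis-fused 6,7-dimethyl-6,7-bis(4-methoxy-3-methyl-2-oxo-2H-pyran-6-yl)-3-oxabicyclo[3.2.0]heptan-2-one (racemic) | C[C@]1(c2cc(OC)c(C)c(=O)o2)[C@@H]2C(=O)OC[C@@H]2[C@@]1(C)c1cc(OC)c(C)c(=O)o1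
F8 | step 10 | 2-(hydroxymethyl)-3,4-dimethyl-3,4-bis(4-methoxy-3-methyl-2-oxo-2H-pyran-6-yl)cyclobutane-1-carboxylic acid (racemic, all-cis CO2H, CH2OH, CH3, CH3) | C[C@]1(c2cc(OC)c(C)c(=O)o2)[C@H](C(=O)O)[C@H](CO)[C@@]1(C)c1cc(OC)c(C)c(=O)o1
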